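## Retrosynthetic overview

1. The side-chain oxirane is made last, by catalyst-controlled Shi epoxidation of the prenyl olefin; the two ring angelates come from one bis-acylation of a trans-diol with angelic anhydride.
2. The ring oxirane and both ring carbinols come from a 2-methylcyclohex-2-enone that already carries the side-chain angelate: a one-pot O2 hydroxylation/epoxidation, then a hydroxyl-directed ketone reduction.
3. The side chain is joined by an asymmetric Ni/Cr coupling of a ring-bound 1-bromoethenyl group with 4-methylpent-3-enal, and the new carbinol is angeloylated at once.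
4. The carbocycle is formed first, by an amine-catalysed Michael/aldol annulation of a 4-bromo-2,4-dienal with tert-butyl 3-oxopentanoate; this sets the first stereocentre.
5. Ring order: cyclohexene (step 2), ring oxirane (step 6), side-chain oxirane (step 9).

Assumption: 2-bromoacrolein and angelic anhydride are bought (the former distilled before use), and the chromium ligand of step 4 is used in whichever enantiomeric form gives the (3S)-carbinol (written here as R; the sense was not derived).

## Route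

Step 1
Reactants: 1 2-bromoprop-2-enal (2-bromoacrolein); 2 (triphenylphosphoranylidene)acetaldehyde
Product: 3 (2E)-4-bromopenta-2,4-dienal
Conditions: 1 (1.3 equiv), CH2Cl2, 0 °C → rt; short silica plug, used at once
Reagents that add atoms: none
Why: Wittig olefination with the stabilised formyl ylide is E-selective and stops at the dienal because the α-bromo enal is much more electrophilic than the conjugated product.

Step 2
Reactants: 3 (2E)-4-bromopenta-2,4-dienal; 4 tert-butyl 3-oxopentanoate
Product: 7 (5S)-5-(1-bromoethenyl)-2-methylcyclohex-2-en-1-one, via Michael adduct 5 (not isolated), via cyclised keto ester 6 (not isolated)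
Conditions: (R)-2-{bis[3,5-bis(trifluoromethyl)phenyl](trimethylsilyloxy)methyl}pyrrolidine (10 mol %), PhCO2H (10 mol %), toluene, 0 °C → rt; then TsOH·H2O (20 mol %), toluene, 80 °C
Reagents that add atoms: none
Why: Organocatalytic Michael/aldol annulation: the keto ester adds to C3 of the E-iminium ion on the face opposite the CAr2OSiMe3 group (Re face with the R catalyst), which sets the ring stereocentre as S, and acid then drives aldol condensation, tert-butyl ester cleavage and decarboxylation.

Step 3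
Reactants: 8 4-methylpent-3-en-1-ol
Product: 9 4-methylpent-3-enal
Conditions: Dess–Martin periodinane, CH2Cl2, 0 °C; filtered, used at once as a solution
Reagents that add atoms: none
Why: Dess–Martin oxidation is mild enough to give the β,γ-unsaturated aldehyde without moving the double bond into conjugation.

Step 4
Reactants: 7 (5S)-5-(1-bromoethenyl)-2-methylcyclohex-2-en-1-one; 9 4-methylpent-3-enal
Product: 11 (5S)-5-[(3S)-3-hydroxy-6-methylhepta-1,5-dien-2-yl]-2-methylcyclohex-2-en-1-one, via trimethylsilyl ether 10 (not isolated)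
Conditions: CrCl2 (10 mol %), N-{2-[(4R)-4-tert-butyl-4,5-dihydro-1,3-oxazol-2-yl]-6-methylphenyl}methanesulfonamide (11 mol %), Et3N (11 mol %), NiCl2(2,9-dimethyl-1,10-phenanthroline) (2 mol %), Mn, LiCl, Me3SiCl, MeCN, rt; then 1 M HCl, THF, 0 °C
Reagents that add atoms: none
Why: Catalytic asymmetric Nozaki–Hiyama–Kishi coupling: the alkenyl bromide is activated by nickel and passed to chromium, the alkenylchromium adds only to the aldehyde and not to the enone, and the chiral sulfonamide on chromium selects the aldehyde face so that the new carbinol is S.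

Step 5
Reactants: 11 (5S)-5-[(3S)-3-hydroxy-6-methylhepta-1,5-dien-2-yl]-2-methylcyclohex-2-en-1-one; 12 angelic acid, (2Z)-2-methylbut-2-enoic acid
Product: 13 (5S)-2-methyl-5-{(3S)-6-methyl-3-[(2Z)-2-methylbut-2-enoyloxy]hepta-1,5-dien-2-yl}cyclohex-2-en-1-one
Conditions: 12 (1.5 equiv), 2,4,6-trichlorobenzoyl chloride (1.5 equiv), Et3N (3 equiv), toluene, rt, 2 h; then 11, toluene, 75 °C; no DMAP
Reagents that add atoms: none
Why: Yamaguchi-type mixed-anhydride esterification without a nucleophilic amine catalyst acylates the single secondary allylic hydroxyl under neutral conditions that neither isomerise angelate to tiglate nor enolise the enone, and it leaves only the two ring hydroxyls to be acylated later.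

Step 6
Reactants: 13 (5S)-2-methyl-5-{(3S)-6-methyl-3-[(2Z)-2-methylbut-2-enoyloxy]hepta-1,5-dien-2-yl}cyclohex-2-en-1-one
Product: 15 (1S,3R,4R,6S)-3-hydroxy-1-methyl-4-{(3S)-6-methyl-3-[(2Z)-2-methylbut-2-enoyloxy]hepta-1,5-dien-2-yl}-7-oxabicyclo[4.1.0]heptan-2-one, via hydroperoxide salt 14 (not isolated)
Conditions: LiN(iPr)2 (1.1 equiv), THF, −78 °C; O2 (1 atm, sparged), −78 °C, 30 min; then Ar, −20 °C, 0.3 M, 3 h; AcOH
Reagents that add atoms: dioxygen, O=O
Why: Proposed new method: the kinetic cross-conjugated lithium dienolate (formed faster than any deprotonation of, or attack on, the hindered conjugated ester) traps O2 at C6 anti to the C5 side chain, and on warming the resulting lithium α′-peroxide, instead of being reduced, serves as the nucleophilic oxidant in a Weitz–Scheffer epoxidation of the enone of a second molecule (attack at C3 anti to the C5 substituent, so the oxirane is trans to the side chain and cis to the new C–O), leaving the α′-alkoxide, so both atoms of O2 end up in the product and three stereocentres are set; the closest known reactions are enolate oxygenation with O2 (where the hydroperoxide is normally reduced with a phosphite) and enone epoxidation by lithium alkyl peroxides.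

Step 7
Reactants: 15 (1S,3R,4R,6S)-3-hydroxy-1-methyl-4-{(3S)-6-methyl-3-[(2Z)-2-methylbut-2-enoyloxy]hepta-1,5-dien-2-yl}-7-oxabicyclo[4.1.0]heptan-2-one
Product: 16 (1R,2S,3R,4R,6S)-1-methyl-4-{(3S)-6-methyl-3-[(2Z)-2-methylbut-2-enoyloxy]hepta-1,5-dien-2-yl}-7-oxabicyclo[4.1.0]heptane-2,3-diol
Conditions: Me4NBH(OAc)3 (5 equiv), MeCN/AcOH 1:1, −30 → −20 °C
Reagents that add atoms: none
Why: Hydroxyl-directed reduction of the Evans–Saksena type: the C3 hydroxyl binds boron and delivers hydride to the same face of the neighbouring ketone, giving the trans-2,3-diol with the new carbinol anti to the oxirane oxygen, while the angelate ester is inert to the acyloxyborohydride.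

Step 8
Reactants: 16 (1R,2S,3R,4R,6S)-1-methyl-4-{(3S)-6-methyl-3-[(2Z)-2-methylbut-2-enoyloxy]hepta-1,5-dien-2-yl}-7-oxabicyclo[4.1.0]heptane-2,3-diol; 17 angelic anhydride, (2Z)-2-methylbut-2-enoic anhydride
Product: 18 (1S,2S,3R,4R,6S)-1-methyl-4-{(3S)-6-methyl-3-[(2Z)-2-methylbut-2-enoyloxy]hepta-1,5-dien-2-yl}-7-oxabicyclo[4.1.0]heptane-2,3-diyl bis[(2Z)-2-methylbut-2-enoate]
Conditions: LiN(SiMe3)2 (2.1 equiv), THF, −78 °C, 15 min; 17 (3 equiv), −78 → 0 °C; AcOH
Reagents that add atoms: none
Why: Acylation of the dilithium dialkoxide with the symmetric anhydride needs no nucleophilic amine catalyst, so both hindered ring hydroxyls are esterified without Z to E isomerisation to tiglate; the oxirane is safe because the carbon next to the C2 alkoxide is fully substituted, and no stereocentre is touched.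

Step 9
Reactants: 18 (1S,2S,3R,4R,6S)-1-methyl-4-{(3S)-6-methyl-3-[(2Z)-2-methylbut-2-enoyloxy]hepta-1,5-dien-2-yl}-7-oxabicyclo[4.1.0]heptane-2,3-diyl bis[(2Z)-2-methylbut-2-enoate]
Product: 19 (1S,2S,3R,4R,6S)-4-{(3S)-4-[(2R)-3,3-dimethyloxiran-2-yl]-3-[(2Z)-2-methylbut-2-enoyloxy]but-1-en-2-yl}-1-methyl-7-oxabicyclo[4.1.0]heptane-2,3-diyl bis[(2Z)-2-methylbut-2-enoate] (target)
Conditions: Shi ketone from D-fructose (1,2:4,5-di-O-isopropylidene-β-D-erythro-2,3-hexodiulo-2,6-pyranose, 30 mol %), KHSO5 (as Oxone, 1.4 equiv), K2CO3, Bu4NHSO4 (cat.), Na2B4O7/Na2EDTA buffer pH 10.5, MeCN/CH2(OMe)2/H2O, 0 °C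
Reagents that add atoms: potassium peroxymonosulfate, [K+].[O-]S(=O)(=O)OO
Why: Shi asymmetric epoxidation: the chiral dioxirane attacks only the electron-rich trisubstituted prenyl olefin (the 1,1-disubstituted olefin beside an ester and the conjugated angelate olefins react far more slowly), and the spiro transition state of the D-fructose ketone gives the (R)-oxirane.

## Compound list

1 | 2-bromoprop-2-enal (2-bromoacrolein) | C=C(Br)C=O | starting material
2 | (triphenylphosphoranylidene)acetaldehyde | O=CC=P(c1ccccc1)(c1ccccc1)c1ccccc1 | starting material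
3 | (2E)-4-bromopenta-2,4-dienal | C=C(Br)/C=C/C=O | intermediate
4 | tert-butyl 3-oxopentanoate | CCC(=O)CC(=O)OC(C)(C)C | starting material
5 | tert-butyl (3S)-3-(1-bromoethenyl)-5-oxo-2-propanoylpentanoate (C2 epimers; Michael adduct) | C=C(Br)[C@H](C(C(=O)CC)C(=O)OC(C)(C)C)CC=O | intermediate
6 | tert-butyl (6S)-6-(1-bromoethenyl)-3-methyl-2-oxocyclohex-3-ene-1-carboxylate (C1 epimers; cyclised keto ester) | C=C(Br)[C@H]1CC=C(C)C(=O)C1C(=O)OC(C)(C)C | intermediate
7 | (5S)-5-(1-bromoethenyl)-2-methylcyclohex-2-en-1-one | C=C(Br)[C@H]1CC=C(C)C(=O)C1 | intermediate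
8 | 4-methylpent-3-en-1-ol | CC(C)=CCCO | starting material
9 | 4-methylpent-3-enal | CC(C)=CCC=O | intermediate
10 | (5S)-2-methyl-5-[(3S)-6-methyl-3-(trimethylsilyloxy)hepta-1,5-dien-2-yl]cyclohex-2-en-1-one (trimethylsilyl ether) | C=C([C@H](CC=C(C)C)O[Si](C)(C)C)[C@H]1CC=C(C)C(=O)C1 | intermediate
11 | (5S)-5-[(3S)-3-hydroxy-6-methylhepta-1,5-dien-2-yl]-2-methylcyclohex-2-en-1-one | C=C([C@H](CC=C(C)C)O)[C@H]1CC=C(C)C(=O)C1 | intermediate
12 | angelic acid, (2Z)-2-methylbut-2-enoic acid | C/C=C(/C)C(=O)O | starting material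
13 | (5S)-2-methyl-5-{(3S)-6-methyl-3-[(2Z)-2-methylbut-2-enoyloxy]hepta-1,5-dien-2-yl}cyclohex-2-en-1-one | C=C([C@H](CC=C(C)C)OC(=O)/C(C)=C\C)[C@H]1CC=C(C)C(=O)C1 | intermediate
14 | (5R,6R)-6-hydroperoxy-2-methyl-5-{(3S)-6-methyl-3-[(2Z)-2-methylbut-2-enoyloxy]hepta-1,5-dien-2-yl}cyclohex-2-en-1-one (present as its lithium salt) | C=C([C@H](CC=C(C)C)OC(=O)/C(C)=C\C)[C@H]1CC=C(C)C(=O)[C@@H]1OO | intermediate
15 | (1S,3R,4R,6S)-3-hydroxy-1-methyl-4-{(3S)-6-methyl-3-[(2Z)-2-methylbut-2-enoyloxy]hepta-1,5-dien-2-yl}-7-oxabicyclo[4.1.0]heptan-2-one | C=C([C@H](CC=C(C)C)OC(=O)/C(C)=C\C)[C@H]1C[C@@H]2O[C@]2(C)C(=O)[C@@H]1O | intermediate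
16 | (1R,2S,3R,4R,6S)-1-methyl-4-{(3S)-6-methyl-3-[(2Z)-2-methylbut-2-enoyloxy]hepta-1,5-dien-2-yl}-7-oxabicyclo[4.1.0]heptane-2,3-diol | C=C([C@H](CC=C(C)C)OC(=O)/C(C)=C\C)[C@H]1C[C@@H]2O[C@]2(C)[C@@H](O)[C@@H]1O | intermediate
17 | angelic anhydride, (2Z)-2-methylbut-2-enoic anhydride | C/C=C(/C)C(=O)OC(=O)/C(C)=C\C | starting material
18 | (1S,2S,3R,4R,6S)-1-methyl-4-{(3S)-6-methyl-3-[(2Z)-2-methylbut-2-enoyloxy]hepta-1,5-dien-2-yl}-7-oxabicyclo[4.1.0]heptane-2,3-diyl bis[(2Z)-2-methylbut-2-enoate] | C=C([C@H](CC=C(C)C)OC(=O)/C(C)=C\C)[C@H]1C[C@@H]2O[C@]2(C)[C@@H](OC(=O)/C(C)=C\C)[C@@H]1OC(=O)/C(C)=C\C | intermediate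
19 | (1S,2S,3R,4R,6S)-4-{(3S)-4-[(2R)-3,3-dimethyloxiran-2-yl]-3-[(2Z)-2-methylbut-2-enoyloxy]but-1-en-2-yl}-1-methyl-7-oxabicyclo[4.1.0]heptane-2,3-diyl bis[(2Z)-2-methylbut-2-enoate] | C=C([C@H](C[C@H]1OC1(C)C)OC(=O)/C(C)=C\C)[C@H]1C[C@@H]2O[C@]2(C)[C@@H](OC(=O)/C(C)=C\C)[C@@H]1OC(=O)/C(C)=C\C | target

## Step count and risks

Total steps: 9. Longest linear sequence: 8 (steps 1, 2, 4, 5, 6, 7, 8, 9; step 3 is a one-step side branch).

The three steps most likely to fail:

Step 6 (the proposed new reaction). The risk is that the lithium α′-peroxide decomposes to the 1,2-dione, adds to its own enone, or attacks the side-chain ester before it transfers oxygen to a second molecule. Fallback with known chemistry: setting out from 13, Weitz–Scheffer epoxidation with tert-butyl hydroperoxide and DBU in toluene at 0 °C (non-hydrolytic, so the angelate survives), anti to the C5 side chain as for carvone, gives (1S,4S,6S)-1-methyl-4-{(3S)-6-methyl-3-[(2Z)-2-methylbut-2-enoyloxy]hepta-1,5-dien-2-yl}-7-oxabicyclo[4.1.0]heptan-2-one F1. Its potassium enolate (KN(SiMe3)2, 1.1 equiv, THF, −78 °C) is then hydroxylated with 2-(phenylsulfonyl)-3-phenyloxaziridine anti to the side chain, which comes back to the route at 15.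

Step 4. The risk is poor facial control or turnover with the hindered alkenyl bromide and the easily isomerised aldehyde 9. Fallback that makes the C–C bond on the other side of the carbinol: setting out from 7, reductive carbonylation (PdCl2(PPh3)2, CO/H2, Et3N, toluene, 80 °C) gives 2-[(1S)-4-methyl-5-oxocyclohex-3-en-1-yl]prop-2-enal F2. Allylboration of F2 with allylboronic acid pinacol ester and the chiral phosphoric acid (S)-TRIP (toluene, −30 °C) gives (5S)-5-[(3S)-3-hydroxyhexa-1,5-dien-2-yl]-2-methylcyclohex-2-en-1-one F3. Cross-metathesis of F3 with 2-methylbut-2-ene and the second-generation Grubbs catalyst RuCl2(H2IMes)(PCy3)(=CHPh) turns the allyl into the prenyl group and comes back to the route at 11.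

Step 8. The risk is incomplete acylation of the hindered ring hydroxyl next to the oxirane, or base-induced loss of angelate geometry. Fallback that builds the Z olefins in place: setting out from 16, the two ring hydroxyls are esterified with 2-[bis(2-methylphenoxy)phosphoryl]propanoic acid (DCC, DMAP, CH2Cl2) to give (1S,2S,3R,4R,6S)-1-methyl-4-{(3S)-6-methyl-3-[(2Z)-2-methylbut-2-enoyloxy]hepta-1,5-dien-2-yl}-7-oxabicyclo[4.1.0]heptane-2,3-diyl bis{2-[bis(2-methylphenoxy)phosphoryl]propanoate} F4. A twofold Z-selective Horner–Wadsworth–Emmons reaction of F4 with acetaldehyde (NaH, THF, −78 °C) builds the two ring angelates and comes back to the route at 18.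

## Further compounds

F1 | step 6 | (1S,4S,6S)-1-methyl-4-{(3S)-6-methyl-3-[(2Z)-2-methylbut-2-enoyloxy]hepta-1,5-dien-2-yl}-7-oxabicyclo[4.1.0]heptan-2-one | C=C([C@H](CC=C(C)C)OC(=O)/C(C)=C\C)[C@H]1C[C@@H]2O[C@]2(C)C(=O)C1
F2 | step 4 | 2-[(1S)-4-methyl-5-oxocyclohex-3-en-1-yl]prop-2-enal | C=C(C=O)[C@H]1CC=C(C)C(=O)C1
F3 | step 4 | (5S)-5-[(3S)-3-hydroxyhexa-1,5-dien-2-yl]-2-methylcyclohex-2-en-1-one | C=C([C@H](CC=C)O)[C@H]1CC=C(C)C(=O)C1
F4 | step 8 | (1S,2S,3R,4R,6S)-1-methyl-4-{(3S)-6-methyl-3-[(2Z)-2-methylbut-2-enoyloxy]hepta-1,5-dien-2-yl}-7-oxabicyclo[4.1.0]heptane-2,3-diyl bis{2-[bis(2-methylphenoxy)phosphoryl]propanoate} | C=C([C@H](CC=C(C)C)OC(=O)/C(C)=C\C)[C@H]1C[C@@H]2O[C@]2(C)[C@@H](OC(=O)C(C)P(=O)(Oc2ccccc2C)Oc2ccccc2C)[C@@H]1OC(=O)C(C)P(=O)(Oc1ccccc1C)Oc1ccccc1C
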